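The cyclohexene ring (C1 acetoxy carbon, C2 methylene, C3=C4 olefin with methyl on C4, C5 carrying the coumarinyloxymethyl arm, C6 gem-dimethyl) is opened at its trisubstituted C3=C4 double bond. Ring-closing olefin metathesis of an acyclic 1,7-diene diol, in which an allyl group on C1 and an isopropenyl group on C5 flank the quaternary C6, forms this bond and the ring in one operation with loss of ethene. The diene comes from prenyl senecioate: an enantioselective boron ester-enolate Claisen rearrangement sets C5 and C6, and an amide iodolactonization (temporary lactone ring) relays C5 to C1 in the trans sense. Etherification and acetylation finish.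

Key step: step 6

Assumption: the (S,S)-bromoborane is taken to deliver the (R)-acid 4; should the sense of induction be the reverse, its (R,R)-antipode is used and nothing else changes.

Step 1
Reactants: 1 prenyl senecioate (3-methylbut-2-en-1-yl 3-methylbut-2-enoate; flavour-grade catalogue compound)
Product: 4 (2R)-3,3-dimethyl-2-(prop-1-en-2-yl)pent-4-enoic acid, via boron ketene acetal 2 (not isolated), via acyloxyborane 3 (not isolated)
Conditions: (4S,5S)-bromoborane (1.2 equiv, made beforehand in the flask from the (S,S)-bis-sulfonamide and BBr3, CH2Cl2, then evaporated), Et3N, toluene–hexane, −78 °C then 4 °C; H2O work-up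
Reagents that add atoms: (4S,5S)-2-bromo-1,3-bis{[3,5-bis(trifluoromethyl)phenyl]sulfonyl}-4,5-diphenyl-1,3,2-diazaborolidine, BrB1N(S(=O)(=O)c2cc(C(F)(F)F)cc(C(F)(F)F)c2)[C@@H](c2ccccc2)[C@H](c2ccccc2)N1S(=O)(=O)c1cc(C(F)(F)F)cc(C(F)(F)F)c1 (its atoms are held only in intermediates 2 and 3 and leave on work-up; no reagent atom other than hydrogen remains in 4)
Why: Chiral-boron-mediated enantioselective Ireland–Claisen rearrangement: soft γ-enolisation of the boron-complexed senecioate gives the O-boron dienolate, which rearranges through a chair [3,3] transition state in which the C2-symmetric diazaborolidine shields one enolate face, so the α-stereocenter (R) is set by the reagent while the CMe2 terminus becomes the quaternary carbon.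

Step 2
Reactants: 4 (2R)-3,3-dimethyl-2-(prop-1-en-2-yl)pent-4-enoic acid
Product: 6 (2R)-N,N,3,3-tetramethyl-2-(prop-1-en-2-yl)pent-4-enamide, via acid chloride 5 (not isolated)
Conditions: (COCl)2, cat. DMF, CH2Cl2, 0 °C → rt, evaporate; Me2NH (2 M in THF, 3 equiv), CH2Cl2, 0 °C
Reagents that add atoms: dimethylamine, CNC; oxalyl chloride, O=C(Cl)C(Cl)=O (its chlorine is held only in intermediate 5)
Why: Acid chloride formation followed by aminolysis (nucleophilic acyl substitution) should proceed without loss of the α-stereocenter, because no base stronger than dimethylamine is present and the α-hydrogen is shielded by the neighbouring quaternary carbon.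

Step 3
Reactants: 6 (2R)-N,N,3,3-tetramethyl-2-(prop-1-en-2-yl)pent-4-enamide
Product: 8 (3R,5S)-5-(iodomethyl)-4,4-dimethyl-3-(prop-1-en-2-yl)oxolan-2-one, via iminium lactone iodide 7 (not isolated)
Conditions: I2 (3 equiv), THF–H2O (1:1), rt, dark; Na2S2O3 (aq) work-up
Reagents that add atoms: iodine, II; water, O (it supplies the carbonyl oxygen of the lactone)
Why: Amide-directed iodolactonization (5-exo halocyclisation): the amide oxygen opens the iodonium ion of the γ,δ-vinyl group, and allylic 1,3-strain between an N-methyl group and the α-isopropenyl group holds that group pseudoaxial and the CH2I arm pseudoequatorial in the cyclic imidate transition state, so the new carbinol stereocenter should form trans to the α-substituent, while the β,γ-isopropenyl olefin would need a four-membered closure and is left alone.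

Step 4
Reactants: 8 (3R,5S)-5-(iodomethyl)-4,4-dimethyl-3-(prop-1-en-2-yl)oxolan-2-one
Product: 9 (3R,5R)-4,4-dimethyl-5-(prop-2-en-1-yl)-3-(prop-1-en-2-yl)oxolan-2-one
Conditions: CH2=CHMgBr (4 equiv), CuI (2 equiv), THF, −40 → 0 °C; NH4Cl (aq)
Reagents that add atoms: vinylmagnesium bromide, C=C[Mg]Br
Why: Substitution of a primary iodide by a vinyl homocuprate (organocuprate alkylation) should join the vinyl group to the CH2 carbon without touching either stereocenter, the soft, weakly basic cuprate sparing the hindered lactone carbonyl at low temperature.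

Step 5
Reactants: 9 (3R,5R)-4,4-dimethyl-5-(prop-2-en-1-yl)-3-(prop-1-en-2-yl)oxolan-2-one
Product: 10 (2R,4R)-3,3-dimethyl-2-(prop-1-en-2-yl)hept-6-ene-1,4-diol
Conditions: LiAlH4, THF, 0 °C → rt; H2O, aq NaOH work-up
Reagents that add atoms: none
Why: Hydride reduction of the lactone to the 1,4-diol leaves the isolated olefins and both stereocenters unchanged.

Step 6
Reactants: 10 (2R,4R)-3,3-dimethyl-2-(prop-1-en-2-yl)hept-6-ene-1,4-diol
Product: 11 (1R,5R)-5-(hydroxymethyl)-4,6,6-trimethylcyclohex-3-en-1-ol
Conditions: second-generation Grubbs catalyst RuCl2(=CHPh)(H2IMes)(PCy3) (5 mol%), 1,4-benzoquinone (10 mol%), CH2Cl2 (5 mM), 40 °C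
Reagents that add atoms: none
Why: Ring-closing olefin metathesis by the metallacyclobutane mechanism: the ruthenium benzylidene first exchanges onto the unhindered monosubstituted allyl terminus, the resulting alkylidene at C3 adds intramolecularly to the isopropenyl olefin, and cycloreversion of the ruthenacyclobutane releases the C3=C4 olefin and, after turnover, ethene. The closest known reaction type is ring-closing metathesis of a 1,7-diene bearing one 1,1-disubstituted olefin to a trisubstituted cyclohexene. The carbocycle closes as a six-membered ring by joining the two internal olefin carbons C3 and C4 while the terminal CH2 groups are expelled, the only ring size this diene can give. No stereocenter is formed, and C1 and C5 are sp3 spectators that are not touched. The step needs reaction of the two terminal olefins without prior olefin migration: the gem-dimethyl group at C6 (Thorpe–Ingold effect) brings the olefins together, benzoquinone suppresses ruthenium hydride isomerisation, and the two free hydroxyls (neither allylic) are tolerated. The coumarin double bond, a possible competing olefin, is introduced only after this step, and closing the ring first also removes any chance of tetrahydrofuran formation from the 1,4-diol in the etherification, since the trans ring diol cannot bridge.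

Step 7
Reactants: 11 (1R,5R)-5-(hydroxymethyl)-4,6,6-trimethylcyclohex-3-en-1-ol; 12 umbelliferone (7-hydroxy-2H-chromen-2-one)
Product: 13 7-{[(1R,5R)-5-hydroxy-2,6,6-trimethylcyclohex-2-en-1-yl]methoxy}-2H-chromen-2-one
Conditions: PPh3, DIAD, THF, 0 °C → rt
Reagents that add atoms: none
Why: Mitsunobu etherification: the primary alcohol is activated as its alkoxyphosphonium ion and displaced by the phenoxide of the acidic coumarinol, while the secondary alcohol next to the quaternary carbon is too hindered to be activated, so no stereocenter is involved.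

Step 8
Reactants: 13 7-{[(1R,5R)-5-hydroxy-2,6,6-trimethylcyclohex-2-en-1-yl]methoxy}-2H-chromen-2-one
Product: 14 [(1R,5R)-4,6,6-trimethyl-5-{[(2-oxo-2H-chromen-7-yl)oxy]methyl}cyclohex-3-en-1-yl] acetate
Conditions: Ac2O, DMAP (cat.), pyridine, CH2Cl2, rt
Reagents that add atoms: acetic anhydride, CC(=O)OC(C)=O
Why: DMAP-catalysed acylation of the hindered secondary alcohol takes place at oxygen with retention at the carbinol carbon and leaves the coumarin lactone untouched.

Compound list
1 | prenyl senecioate (3-methylbut-2-en-1-yl 3-methylbut-2-enoate) | CC(C)=CC(=O)OCC=C(C)C | starting material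
2 | boron ketene acetal: O-[(4S,5S)-1,3-bis{[3,5-bis(trifluoromethyl)phenyl]sulfonyl}-4,5-diphenyl-1,3,2-diazaborolidin-2-yl] dienolate of 1 (enolate geometry not specified; formed in the flask) | C=C(C)C=C(OCC=C(C)C)OB1N(S(=O)(=O)c2cc(C(F)(F)F)cc(C(F)(F)F)c2)[C@@H](c2ccccc2)[C@H](c2ccccc2)N1S(=O)(=O)c1cc(C(F)(F)F)cc(C(F)(F)F)c1 | intermediate
3 | acyloxyborane: (4S,5S)-1,3-bis{[3,5-bis(trifluoromethyl)phenyl]sulfonyl}-4,5-diphenyl-1,3,2-diazaborolidin-2-yl (2R)-3,3-dimethyl-2-(prop-1-en-2-yl)pent-4-enoate (formed in the flask) | C=C(C)[C@@H](C(=O)OB1N(S(=O)(=O)c2cc(C(F)(F)F)cc(C(F)(F)F)c2)[C@@H](c2ccccc2)[C@H](c2ccccc2)N1S(=O)(=O)c1cc(C(F)(F)F)cc(C(F)(F)F)c1)C(C)(C)C=C | intermediate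
4 | (2R)-3,3-dimethyl-2-(prop-1-en-2-yl)pent-4-enoic acid | C=C(C)[C@@H](C(=O)O)C(C)(C)C=C | intermediate
5 | (2R)-3,3-dimethyl-2-(prop-1-en-2-yl)pent-4-enoyl chloride (formed in the flask) | C=C(C)[C@@H](C(Cl)=O)C(C)(C)C=C | intermediate
6 | (2R)-N,N,3,3-tetramethyl-2-(prop-1-en-2-yl)pent-4-enamide | C=C(C)[C@@H](C(=O)N(C)C)C(C)(C)C=C | intermediate
7 | N-[(3R,5S)-5-(iodomethyl)-4,4-dimethyl-3-(prop-1-en-2-yl)oxolan-2-ylidene]-N-methylmethanaminium iodide (formed in the flask) | C[N+](C)=C1O[C@H](CI)C(C)(C)[C@H]1C(C)=C.[I-] | intermediate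
8 | (3R,5S)-5-(iodomethyl)-4,4-dimethyl-3-(prop-1-en-2-yl)oxolan-2-one | O=C1O[C@H](CI)C(C)(C)[C@H]1C(C)=C | intermediate
9 | (3R,5R)-4,4-dimethyl-5-(prop-2-en-1-yl)-3-(prop-1-en-2-yl)oxolan-2-one | O=C1O[C@H](CC=C)C(C)(C)[C@H]1C(C)=C | intermediate
10 | (2R,4R)-3,3-dimethyl-2-(prop-1-en-2-yl)hept-6-ene-1,4-diol | C=CC[C@@H](O)C(C)(C)[C@H](CO)C(C)=C | intermediate
11 | (1R,5R)-5-(hydroxymethyl)-4,6,6-trimethylcyclohex-3-en-1-ol | O[C@@H]1CC=C(C)[C@@H](CO)C1(C)C | intermediate
12 | umbelliferone (7-hydroxy-2H-chromen-2-one) | Oc1ccc2ccc(=O)oc2c1 | starting material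
13 | 7-{[(1R,5R)-5-hydroxy-2,6,6-trimethylcyclohex-2-en-1-yl]methoxy}-2H-chromen-2-one | O[C@@H]1CC=C(C)[C@@H](COc2ccc3ccc(=O)oc3c2)C1(C)C | intermediate
14 | [(1R,5R)-4,6,6-trimethyl-5-{[(2-oxo-2H-chromen-7-yl)oxy]methyl}cyclohex-3-en-1-yl] acetate | CC(=O)O[C@@H]1CC=C(C)[C@@H](COc2ccc3ccc(=O)oc3c2)C1(C)C | target

Total step count: 8. Longest linear sequence: 8 steps (from 1 to 14).

Steps most likely to fail

Step 4. The substitution may stall at the hindered primary carbon–iodine bond, or the cuprate may transfer electrons and expel the neighbouring acyloxy group (reductive opening of the lactone back to the unsaturated acid). The fallback makes the same carbon–carbon bond by epoxide opening instead. Setting out from 8, K2CO3 in MeOH at 0 °C should open the lactone to methyl (2R,4S)-4-hydroxy-5-iodo-3,3-dimethyl-2-(prop-1-en-2-yl)pentanoate F1, whose alkoxide should close at once to the epoxy ester methyl (2R)-3-methyl-3-[(2S)-oxiran-2-yl]-2-(prop-1-en-2-yl)butanoate F2. Copper-catalysed opening of the terminal epoxide at its CH2 carbon (CH2=CHMgBr, 10 mol% CuI, THF, −40 °C) should then give methyl (2R,4R)-4-hydroxy-3,3-dimethyl-2-(prop-1-en-2-yl)hept-6-enoate F3, which lactonises on mildly acidic work-up (cat. TsOH, CH2Cl2) and so comes back to the route at 9.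

Step 1. Soft γ-enolisation of the conjugated ester may be incomplete, or the dienolate may form as a mixture of geometries so that facial discrimination by the boron controller is eroded. The fallback separates the enantiomers instead of inducing them. Setting out from 1, the classical Ireland–Claisen rearrangement (LiN(iPr)2, TMSCl, THF, −78 °C → rt) should pass through the trimethylsilyl ketene acetal F4 and the trimethylsilyl ester F5 to racemic 3,3-dimethyl-2-(prop-1-en-2-yl)pent-4-enoic acid F6 after aqueous acid. Crystallisation with 1-phenylethylamine (as a single enantiomer, whichever gives the crystalline salt of the (R)-acid) should furnish 1-phenylethylammonium (2R)-3,3-dimethyl-2-(prop-1-en-2-yl)pent-4-enoate F7, and acidification (aq HCl) comes back to the route at 4.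

Step 7. Displacement at the β-branched alkoxyphosphonium ion may be slower than its elimination or than alkylation of the hydrazide by-product. The fallback forms the aryl–oxygen bond instead of the alkyl–oxygen bond, so that no substitution at the hindered carbon is needed. Setting out from 11, palladium-catalysed C–O coupling of its primary hydroxyl with purchased 7-bromo-2H-chromen-2-one (O=c1ccc2ccc(Br)cc2o1) under Pd2(dba)3 (zerovalent palladium), RockPhos, Cs2CO3, toluene, 80 °C should give the ether directly and come back to the route at 13. The hindered secondary hydroxyl should not compete, and the fallback makes no new compound (F0).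

Further compounds
F1 | step 4 | methyl (2R,4S)-4-hydroxy-5-iodo-3,3-dimethyl-2-(prop-1-en-2-yl)pentanoate | C=C(C)[C@@H](C(=O)OC)C(C)(C)[C@H](O)CI
F2 | step 4 | methyl (2R)-3-methyl-3-[(2S)-oxiran-2-yl]-2-(prop-1-en-2-yl)butanoate | C=C(C)[C@@H](C(=O)OC)C(C)(C)[C@H]1CO1
F3 | step 4 | methyl (2R,4R)-4-hydroxy-3,3-dimethyl-2-(prop-1-en-2-yl)hept-6-enoate | C=CC[C@@H](O)C(C)(C)[C@H](C(=O)OC)C(C)=C
F4 | step 1 | trimethylsilyl ketene acetal of 1 (1-[(3-methylbut-2-en-1-yl)oxy]-1-(trimethylsilyloxy)-3-methylbuta-1,3-diene) | C=C(C)C=C(OCC=C(C)C)O[Si](C)(C)C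
F5 | step 1 | trimethylsilyl 3,3-dimethyl-2-(prop-1-en-2-yl)pent-4-enoate (racemic) | C=C(C)C(C(=O)O[Si](C)(C)C)C(C)(C)C=C
F6 | step 1 | 3,3-dimethyl-2-(prop-1-en-2-yl)pent-4-enoic acid (racemic) | C=C(C)C(C(=O)O)C(C)(C)C=C
F7 | step 1 | 1-phenylethylammonium (2R)-3,3-dimethyl-2-(prop-1-en-2-yl)pent-4-enoate (hand of the amine not drawn) | C=C(C)[C@@H](C(=O)[O-])C(C)(C)C=C.CC([NH3+])c1ccccc1
F0 | step 7 | none | none
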